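**Plan**
- Cuts, in retrosynthetic order: the two silyl masks on O5 and O4'; C2–C3 of ring C (carbene C–H insertion); the diazo group at C3 (back to a methyl ketone); C8–C1'' (prenyl, delivered from O5 by a para-Claisen shift); O1–C2 (Mitsunobu with the ring B benzyl alcohol); C4a–C4 (acylation of 3,4,5-trimethoxyphenol).
- Enabling feature: the C2–H bond is benzylic to ring B and alpha to the ring oxygen O1. C3 is alpha to the C4 ketone on ring A, so a carbene at C3 lies 1,6 to a doubly activated C–H bond.
- Forward order: rings A and B are bought. Ring A is acetylated and O5 freed, ring B is attached to O1, the prenyl group moves from O5 to C8, O5 is silylated, and the acetyl CH3 becomes CHN2. Ring C, the only ring made, closes last.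
- Stereochemistry: C2 is the only stereocentre. The chiral dirhodium carboxylate sets it during ring closure by choosing one of the two enantiotopic benzylic hydrogens, and a base-free desilylation preserves it.

Key step: step 10

Remark: atom labels follow flavanone numbering (O1, C2, C3, C4, C4a, C5 to C8, C8a; ring B primed; prenyl C1'' onward). TBS = tert-butyldimethylsilyl.
Assumption: the catalyst made from tert-leucine is used as whichever enantiomer selects the pro-S benzylic hydrogen.

**Step 1**
Reactants: 1 3,4,5-trimethoxyphenol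
Product: 2 1-(6-hydroxy-2,3,4-trimethoxyphenyl)ethanone
Conditions: AcOH, BF3·OEt2 (solvent), 85 °C; H2O
Reagents that add atoms: acetic acid CC(=O)O
Why: Friedel–Crafts acylation (O-acylation followed by a Fries-type shift) of the electron-rich phenol goes to one of its two equivalent ortho positions, and the boron chelate of the ortho-hydroxy ketone deactivates the ring against a second acylation.

**Step 2**
Reactants: 2 1-(6-hydroxy-2,3,4-trimethoxyphenyl)ethanone
Product: 3 1-(2,6-dihydroxy-3,4-dimethoxyphenyl)ethanone
Conditions: AlCl3 (3 equiv), CH2Cl2, 0 °C to reflux; 1 M HCl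
Reagents that add atoms: none
Why: Chelation-assisted Lewis-acid ether cleavage should take the methoxy group ortho to the ketone, which is the most crowded one and gives an acyl-stabilised phenolate, as in the known conversion of 2-hydroxy-6-methoxyacetophenones into 2,6-dihydroxyacetophenones.

**Step 3**
Reactants: 4 4-hydroxybenzaldehyde
Product: 5 4-(tert-butyldimethylsilyloxy)benzaldehyde
Conditions: TBSCl, imidazole, CH2Cl2, rt
Reagents that add atoms: tert-butyldimethylsilyl chloride CC(C)(C)[Si](C)(C)Cl
Why: This is a routine imidazole-promoted silylation of a phenol.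

**Step 4**
Reactants: 5 4-(tert-butyldimethylsilyloxy)benzaldehyde
Product: 6 4-(tert-butyldimethylsilyloxy)benzyl alcohol
Conditions: NaBH4, MeOH, 0 °C
Reagents that add atoms: none
Why: Borohydride reduction of the aryl aldehyde is fast at 0 °C and leaves the aryl silyl ether intact.

**Step 5**
Reactants: 3 1-(2,6-dihydroxy-3,4-dimethoxyphenyl)ethanone; 6 4-(tert-butyldimethylsilyloxy)benzyl alcohol (1.0 equiv)
Product: 7 1-[6-(4-tert-butyldimethylsilyloxybenzyloxy)-2-hydroxy-3,4-dimethoxyphenyl]ethanone
Conditions: PPh3, DIAD, THF, 0 °C to rt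
Reagents that add atoms: none
Why: Mitsunobu etherification, neutral and so safe for the aryl silyl ether, should take the hydroxyl beside the unsubstituted ring carbon (future O1 beside future C8), because the other hydroxyl is wedged between acetyl and methoxy groups and keeps its hydrogen bond to the ketone, the pattern known from partial alkylation of 3-substituted 2,6-dihydroxyacetophenones.

**Step 6**
Reactants: 7 1-[6-(4-tert-butyldimethylsilyloxybenzyloxy)-2-hydroxy-3,4-dimethoxyphenyl]ethanone; 8 3-methylbut-2-en-1-ol (prenol)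
Product: 9 1-[6-(4-tert-butyldimethylsilyloxybenzyloxy)-3,4-dimethoxy-2-(3-methylbut-2-enyloxy)phenyl]ethanone
Conditions: PPh3, DIAD, THF, 0 °C to rt
Reagents that add atoms: none
Why: A second Mitsunobu etherification, precedented for chelated ortho-hydroxyacetophenones with prenol, places the prenyl group on the future O5 by SN2 attack at the primary carbon without any base.

**Step 7**
Reactants: 9 1-[6-(4-tert-butyldimethylsilyloxybenzyloxy)-3,4-dimethoxy-2-(3-methylbut-2-enyloxy)phenyl]ethanone
Product: 11 1-[2-(4-tert-butyldimethylsilyloxybenzyloxy)-6-hydroxy-4,5-dimethoxy-3-(3-methylbut-2-enyl)phenyl]ethanone, via ortho-dienone 10 (not isolated)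
Conditions: Eu(fod)3 (10 mol %), NaHCO3, PhCl, 85 °C
Reagents that add atoms: none
Why: In this para-Claisen rearrangement (aromatic Claisen then Cope, two [3,3] shifts) both ortho carbons of the prenyl ether are blocked, so the reverse-prenyl dienone 10 passes the chain on to the free para carbon (future C8) with the normal prenyl orientation restored, and Eu(fod)3 held between the ketone and ether oxygens lowers the temperature as in the known 5-O-prenyl to 8-C-prenyl shift of flavonoids.

**Step 8**
Reactants: 11 1-[2-(4-tert-butyldimethylsilyloxybenzyloxy)-6-hydroxy-4,5-dimethoxy-3-(3-methylbut-2-enyl)phenyl]ethanone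
Product: 12 1-[2-(4-tert-butyldimethylsilyloxybenzyloxy)-6-(tert-butyldimethylsilyloxy)-4,5-dimethoxy-3-(3-methylbut-2-enyl)phenyl]ethanone
Conditions: TBSCl, imidazole, DMAP (cat.), DMF, 40 °C
Reagents that add atoms: tert-butyldimethylsilyl chloride CC(C)(C)[Si](C)(C)Cl
Why: Silylation of the only free phenol masks O5 with a group that has a poorly nucleophilic oxygen and no activated C–H bond, which is what the carbene step requires.

**Step 9**
Reactants: 12 1-[2-(4-tert-butyldimethylsilyloxybenzyloxy)-6-(tert-butyldimethylsilyloxy)-4,5-dimethoxy-3-(3-methylbut-2-enyl)phenyl]ethanone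
Product: 14 2-diazo-1-[2-(4-tert-butyldimethylsilyloxybenzyloxy)-6-(tert-butyldimethylsilyloxy)-4,5-dimethoxy-3-(3-methylbut-2-enyl)phenyl]ethanone, via trifluoroacetyl diketone 13 (not isolated)
Conditions: LiN(SiMe3)2, THF, −78 °C; CF3CO2CH2CF3, −78 °C; aq. HCl wash; then MsN3, Et3N, H2O (1 equiv), MeCN, rt
Reagents that add atoms: methanesulfonyl azide CS(=O)(=O)N=[N+]=[N-] (the two diazo nitrogens of 14); 2,2,2-trifluoroethyl trifluoroacetate O=C(OCC(F)(F)F)C(F)(F)F (the trifluoroacetyl group of 13 only)
Why: In this detrifluoroacetylative diazo transfer the lithium enolate of the methyl ketone is trifluoroacetylated (Claisen condensation) to activate the carbon, the sulfonyl azide delivers N2 while the trifluoroacetyl group leaves as the N-sulfonyl amide, and trapping at −78 °C should come before any silyl transfer from the ortho oxygen to the enolate.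

**Step 10**
Reactants: 14 2-diazo-1-[2-(4-tert-butyldimethylsilyloxybenzyloxy)-6-(tert-butyldimethylsilyloxy)-4,5-dimethoxy-3-(3-methylbut-2-enyl)phenyl]ethanone
Product: 15 (2S)-5,4'-bis(tert-butyldimethylsilyloxy)-6,7-dimethoxy-8-(3-methylbut-2-enyl)flavanone
Conditions: Rh2(PTTL)4 (dirhodium tetrakis[N-phthaloyl-tert-leucinate], 2 mol %, enantiomer giving the (2S)-flavanone), PhCF3, 4 Å MS, slow addition of 14 at high dilution, 0 °C to rt
Reagents that add atoms: none
Why: Loss of N2 from 14 at the divalent-rhodium dimer gives an electrophilic acyl carbene at C3, which inserts in a concerted, asynchronous three-centre event into one benzylic C2–H bond and forms C2–C3 and C3–H with retention at C2. The closest known reaction type is the dirhodium-carboxylate-catalysed intramolecular C–H insertion of ortho-alkoxyaryl diazoketones to chroman-4-ones, which has also been run with chiral carboxylates. Ring C closes as a six-membered ring by 1,6-insertion (C3, C4, C4a, C8a, O1, C2), since the 1,5 position is O1 itself and carries no hydrogen. C2 is controlled by the chiral pocket of the phthaloyl-tert-leucinate ligands, which should pick the pro-S of the two enantiotopic hydrogens and so give 2S. The step needs insertion to outrun attack of O1 on the carbene (five-membered oxonium ylide, then Stevens-type 1,2-benzyl shift); for this the C2–H bond is made hydridic by O1 and the para-silyloxyphenyl ring, O1 is a weakly basic aryl ether crowded by the prenyl and acyl groups, and the bulky ligand wall in a non-coordinating solvent disfavours ylide formation. The prenyl alkene and its allylic CH2 are out of reach because they sit meta to the acyl carbon and any ring to them would be a three- to five-atom meta bridge, ring A has no free C–H, and dilution suppresses carbene dimers.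

**Step 11**
Reactants: 15 (2S)-5,4'-bis(tert-butyldimethylsilyloxy)-6,7-dimethoxy-8-(3-methylbut-2-enyl)flavanone
Product: 16 (2S)-5-hydroxy-2-(4-hydroxyphenyl)-6,7-dimethoxy-8-(3-methylbut-2-enyl)chroman-4-one (CNP0104932.1)
Conditions: HF·pyridine, pyridine, THF, 0 °C
Reagents that add atoms: none
Why: Fluoride-driven cleavage of both aryl silyl ethers in a pyridine-buffered, weakly acidic medium avoids the base-induced retro-oxa-Michael ring opening that would racemise C2, and it leaves the prenyl alkene, which has no neighbouring free hydroxyl, untouched.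

**Compound list**
1 | 3,4,5-trimethoxyphenol | COc1cc(O)cc(OC)c1OC | starting material
2 | 1-(6-hydroxy-2,3,4-trimethoxyphenyl)ethanone | CC(=O)c1c(O)cc(OC)c(OC)c1OC | intermediate
3 | 1-(2,6-dihydroxy-3,4-dimethoxyphenyl)ethanone | CC(=O)c1c(O)cc(OC)c(OC)c1O | intermediate
4 | 4-hydroxybenzaldehyde | O=Cc1ccc(O)cc1 | starting material
5 | 4-(tert-butyldimethylsilyloxy)benzaldehyde | CC(C)(C)[Si](C)(C)Oc1ccc(C=O)cc1 | intermediate
6 | 4-(tert-butyldimethylsilyloxy)benzyl alcohol | CC(C)(C)[Si](C)(C)Oc1ccc(CO)cc1 | intermediate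
7 | 1-[6-(4-tert-butyldimethylsilyloxybenzyloxy)-2-hydroxy-3,4-dimethoxyphenyl]ethanone | CC(=O)c1c(O)c(OC)c(OC)cc1OCc2ccc(O[Si](C)(C)C(C)(C)C)cc2 | intermediate
8 | 3-methylbut-2-en-1-ol (prenol) | CC(C)=CCO | starting material
9 | 1-[6-(4-tert-butyldimethylsilyloxybenzyloxy)-3,4-dimethoxy-2-(3-methylbut-2-enyloxy)phenyl]ethanone | CC(=O)c1c(OCC=C(C)C)c(OC)c(OC)cc1OCc2ccc(O[Si](C)(C)C(C)(C)C)cc2 | intermediate
10 | 2-acetyl-3-(4-tert-butyldimethylsilyloxybenzyloxy)-5,6-dimethoxy-6-(2-methylbut-3-en-2-yl)cyclohexa-2,4-dien-1-one (ortho-dienone, racemic, drawn for the shift to the methoxy-bearing ortho carbon) | CC(=O)C1=C(OCc2ccc(O[Si](C)(C)C(C)(C)C)cc2)C=C(OC)C(OC)(C(C)(C)C=C)C1=O | intermediate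
11 | 1-[2-(4-tert-butyldimethylsilyloxybenzyloxy)-6-hydroxy-4,5-dimethoxy-3-(3-methylbut-2-enyl)phenyl]ethanone | CC(=O)c1c(O)c(OC)c(OC)c(CC=C(C)C)c1OCc2ccc(O[Si](C)(C)C(C)(C)C)cc2 | intermediate
12 | 1-[2-(4-tert-butyldimethylsilyloxybenzyloxy)-6-(tert-butyldimethylsilyloxy)-4,5-dimethoxy-3-(3-methylbut-2-enyl)phenyl]ethanone | CC(=O)c1c(O[Si](C)(C)C(C)(C)C)c(OC)c(OC)c(CC=C(C)C)c1OCc2ccc(O[Si](C)(C)C(C)(C)C)cc2 | intermediate
13 | 4,4,4-trifluoro-1-[2-(4-tert-butyldimethylsilyloxybenzyloxy)-6-(tert-butyldimethylsilyloxy)-4,5-dimethoxy-3-(3-methylbut-2-enyl)phenyl]butane-1,3-dione | O=C(CC(=O)C(F)(F)F)c1c(O[Si](C)(C)C(C)(C)C)c(OC)c(OC)c(CC=C(C)C)c1OCc2ccc(O[Si](C)(C)C(C)(C)C)cc2 | intermediate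
14 | 2-diazo-1-[2-(4-tert-butyldimethylsilyloxybenzyloxy)-6-(tert-butyldimethylsilyloxy)-4,5-dimethoxy-3-(3-methylbut-2-enyl)phenyl]ethanone | COc1c(O[Si](C)(C)C(C)(C)C)c(C(=O)C=[N+]=[N-])c(OCc2ccc(O[Si](C)(C)C(C)(C)C)cc2)c(CC=C(C)C)c1OC | intermediate
15 | (2S)-5,4'-bis(tert-butyldimethylsilyloxy)-6,7-dimethoxy-8-(3-methylbut-2-enyl)flavanone | COc1c(O[Si](C)(C)C(C)(C)C)c2c(c(CC=C(C)C)c1OC)O[C@H](c1ccc(O[Si](C)(C)C(C)(C)C)cc1)CC2=O | intermediate
16 | (2S)-5-hydroxy-2-(4-hydroxyphenyl)-6,7-dimethoxy-8-(3-methylbut-2-enyl)chroman-4-one | COc1c(O)c2c(c(CC=C(C)C)c1OC)O[C@H](c1ccc(O)cc1)CC2=O | target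

**Total step count:** 11. **Longest linear sequence:** 9 steps (1, 2, 5, 6, 7, 8, 9, 10, 11).

**Steps most likely to fail**

**Step 10.**
- Risk: O1 may attack the carbene faster than the C–H bond reacts, after which the ylide would hand the benzyl group to C3 by a 1,2-shift. An acceptor-only carbene may also discriminate weakly between the two benzylic hydrogens.
- Fallback: it gives up the C2–C3 closure, builds ring C first and brings in ring B by a known asymmetric conjugate arylation. It sets out from 2.
- Condensation with N,N-dimethylformamide dimethyl acetal would give the enaminone F1, which aqueous HCl closes to 5,6,7-trimethoxychromen-4-one F2.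
- BCl3 in CH2Cl2 removes the methyl group peri to the carbonyl and gives 5-hydroxy-6,7-dimethoxychromen-4-one F3.
- Mitsunobu etherification with 8 gives the 5-O-prenyl ether F4.
- The Eu(fod)3-catalysed Claisen–Cope shift moves the chain to C8 and gives 5-hydroxy-6,7-dimethoxy-8-prenylchromen-4-one F5.
- TBSCl and imidazole give the 5-O-silyl chromone F6.
- The 1,4-addition of commercial 4-(tert-butyldimethylsilyloxy)phenylboronic acid to F6 uses [Rh(OH)(cod)]2 and an electron-poor chiral biaryl bisphosphine, a reaction type established for chromones. It forms C2–C1' under ligand control and comes back to the route at 15.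

**Step 5.**
- Risk: etherification may spread over both hydroxyls of 3. The demethylation that makes 3 may also run on to the neighbouring methoxy group.
- Fallback: it fixes the regiochemistry through the single free hydroxyl of 2, which is the future O1, and bypasses steps 2, 5 and 6. It sets out from 2.
- Ac2O and pyridine give 2-acetyl-3,4,5-trimethoxyphenyl acetate F7.
- With the ketone now free to chelate, one equivalent of BCl3 at low temperature cleaves the ortho methoxy group and gives 2-acetyl-3-hydroxy-4,5-dimethoxyphenyl acetate F8.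
- Mitsunobu etherification with 8 gives the prenyl ether F9.
- K2CO3 in MeOH removes the acetate and gives 1-[6-hydroxy-3,4-dimethoxy-2-(3-methylbut-2-enyloxy)phenyl]ethanone F10.
- Mitsunobu etherification of F10 with 6 comes back to the route at 9.

**Step 7.**
- Risk: the prenyl ether may lose its allyl unit by ionisation or elimination before the two sigmatropic shifts are complete, or the crowded dienone may shed its acetyl group.
- Fallback: it replaces the sigmatropic relay with a cross-coupling and sets out from 7.
- TBSCl and imidazole give the bis-silyl ether F11.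
- NBS in MeCN brominates the only free position of ring A and gives the aryl bromide F12.
- Stille coupling with tributyl(3-methylbut-2-enyl)stannane and Pd(PPh3)4 in DMF attaches the prenyl group through its primary carbon and comes back to the route at 12.

**Further compounds**
F1 | step 10 | (E)-3-(dimethylamino)-1-(6-hydroxy-2,3,4-trimethoxyphenyl)prop-2-en-1-one | CN(C)/C=C/C(=O)c1c(O)cc(OC)c(OC)c1OC
F2 | step 10 | 5,6,7-trimethoxychromen-4-one | COc1cc2occc(=O)c2c(OC)c1OC
F3 | step 10 | 5-hydroxy-6,7-dimethoxychromen-4-one | COc1cc2occc(=O)c2c(O)c1OC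
F4 | step 10 | 6,7-dimethoxy-5-(3-methylbut-2-enyloxy)chromen-4-one | COc1cc2occc(=O)c2c(OCC=C(C)C)c1OC
F5 | step 10 | 5-hydroxy-6,7-dimethoxy-8-(3-methylbut-2-enyl)chromen-4-one | COc1c(O)c2c(c(CC=C(C)C)c1OC)occc2=O
F6 | step 10 | 5-(tert-butyldimethylsilyloxy)-6,7-dimethoxy-8-(3-methylbut-2-enyl)chromen-4-one | COc1c(O[Si](C)(C)C(C)(C)C)c2c(c(CC=C(C)C)c1OC)occc2=O
F7 | step 5 | 2-acetyl-3,4,5-trimethoxyphenyl acetate | CC(=O)Oc1cc(OC)c(OC)c(OC)c1C(C)=O
F8 | step 5 | 2-acetyl-3-hydroxy-4,5-dimethoxyphenyl acetate | CC(=O)Oc1cc(OC)c(OC)c(O)c1C(C)=O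
F9 | step 5 | 2-acetyl-4,5-dimethoxy-3-(3-methylbut-2-enyloxy)phenyl acetate | CC(=O)Oc1cc(OC)c(OC)c(OCC=C(C)C)c1C(C)=O
F10 | step 5 | 1-[6-hydroxy-3,4-dimethoxy-2-(3-methylbut-2-enyloxy)phenyl]ethanone | CC(=O)c1c(O)cc(OC)c(OC)c1OCC=C(C)C
F11 | step 7 | 1-[6-(4-tert-butyldimethylsilyloxybenzyloxy)-2-(tert-butyldimethylsilyloxy)-3,4-dimethoxyphenyl]ethanone | CC(=O)c1c(O[Si](C)(C)C(C)(C)C)c(OC)c(OC)cc1OCc2ccc(O[Si](C)(C)C(C)(C)C)cc2
F12 | step 7 | 1-[3-bromo-2-(4-tert-butyldimethylsilyloxybenzyloxy)-6-(tert-butyldimethylsilyloxy)-4,5-dimethoxyphenyl]ethanone | CC(=O)c1c(O[Si](C)(C)C(C)(C)C)c(OC)c(OC)c(Br)c1OCc2ccc(O[Si](C)(C)C(C)(C)C)cc2
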